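The route cuts ring C of the flavone at three bonds: C8a–O1, C4a–C4 and O1–C2. In ring A, C8a bears O1 and the adjacent C4a bears the C4 carbonyl. This ortho oxygen/acyl pair is delivered in one operation by inserting an aryne spanning C4a and C8a into the C–O bond of an arylpropiolic acid; the freed phenoxide then closes ring C on the ynone. The aryne precursor is an ortho-silylaryl triflate (silicon at C8a, triflate at C4a) flanked by a 5-tosyloxy group, which steers the addition and later becomes the 5-hydroxyl, and by the 7,8-dimethoxy unit. The partner is 3-(3,4,5-trimethoxyphenyl)propiolic acid.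

Key step: step 6

Assumption: 2-hydroxy-4,5-dimethoxybenzaldehyde is taken as a catalogue compound, chosen because its hydroxyl and formyl groups mark from the start which ring-A oxygen becomes the tosylate and which the triflate.

Step 1
Reactants: 1 2-hydroxy-4,5-dimethoxybenzaldehyde
Product: 2 2-formyl-4,5-dimethoxyphenyl 4-methylbenzenesulfonate
Conditions: TsCl, Et3N, DMAP (cat.), CH2Cl2, 0 °C to rt
Reagents that add atoms: p-toluenesulfonyl chloride, Cc1ccc(cc1)S(=O)(=O)Cl
Why: O-sulfonylation of a phenol under amine base with nucleophilic catalysis should be clean, and it places the tosyl group on the oxygen that becomes O5 of the flavone before any second hydroxyl exists.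

Step 2
Reactants: 2 2-formyl-4,5-dimethoxyphenyl 4-methylbenzenesulfonate
Product: 4 2-hydroxy-4,5-dimethoxyphenyl 4-methylbenzenesulfonate, via aryl formate 3 (not isolated)
Conditions: mCPBA, CH2Cl2, 0 °C to rt; aqueous Na2S2O3/NaHCO3 wash; then Et3N (cat.), MeOH, rt
Reagents that add atoms: meta-chloroperoxybenzoic acid, OOC(=O)c1cccc(Cl)c1
Why: Baeyer–Villiger oxidation of an aryl aldehyde carrying a para methoxy group should proceed with aryl migration to the formate, which is then removed by mild transesterification that leaves the aryl tosylate untouched.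

Step 3
Reactants: 4 2-hydroxy-4,5-dimethoxyphenyl 4-methylbenzenesulfonate
Product: 5 3-bromo-2-hydroxy-4,5-dimethoxyphenyl 4-methylbenzenesulfonate
Conditions: NBS (1.0 equiv), MeCN, −20 to 0 °C, dark
Reagents that add atoms: N-bromosuccinimide, BrN1C(=O)CCC1=O
Why: Electrophilic aromatic bromination should occur ortho to the free hydroxyl, the strongest activator, whose para position is blocked by a methoxy group; the other open position lies next to the deactivating sulfonate.

Step 4
Reactants: 5 3-bromo-2-hydroxy-4,5-dimethoxyphenyl 4-methylbenzenesulfonate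
Product: 8 3,4-dimethoxy-6-(tosyloxy)-2-(trimethylsilyl)phenyl trifluoromethanesulfonate, via aryl trimethylsilyl ether 6 (not isolated), via lithium phenolate 7 (not isolated)
Conditions: HMDS, THF, reflux, then evaporation; n-BuLi (1.05 equiv), THF, −100 to −80 °C; Tf2O, −100 to −78 °C
Reagents that add atoms: hexamethyldisilazane, C[Si](C)(C)N[Si](C)(C)C; triflic anhydride, O=S(=O)(OS(=O)(=O)C(F)(F)F)C(F)(F)F
Why: O-silylation, bromine–lithium exchange, 1,3-retro-Brook migration of silicon from oxygen to carbon and O-triflation of the resulting phenoxide form the standard one-pot entry to ortho-silylaryl triflates; at −100 °C the exchange should outrun attack of n-BuLi on the tosylate, and the aryllithium sits meta to the sulfonate so it cannot eliminate it.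

Step 5
Reactants: 9 5-iodo-1,2,3-trimethoxybenzene; 10 propiolic acid
Product: 11 3-(3,4,5-trimethoxyphenyl)propiolic acid
Conditions: Pd(PPh3)4 (2.5 mol %), DBU (2.4 equiv), DMSO, 35 °C; then 1 M HCl
Reagents that add atoms: none
Why: Copper-free Sonogashira coupling of an aryl iodide with propiolic acid (oxidative addition to zerovalent palladium, transfer of the alkynyl carboxylate, reductive elimination) near room temperature should keep the carboxyl group, which a CuI co-catalyst or heat would remove.

Step 6
Reactants: 8 3,4-dimethoxy-6-(tosyloxy)-2-(trimethylsilyl)phenyl trifluoromethanesulfonate; 11 3-(3,4,5-trimethoxyphenyl)propiolic acid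
Product: 14 7,8-dimethoxy-4-oxo-2-(3,4,5-trimethoxyphenyl)-4H-chromen-5-yl 4-methylbenzenesulfonate (5-tosyloxy-7,8,3',4',5'-pentamethoxyflavone), via aryne 12 (not isolated), via cesium acylphenolate 13 (not isolated)
Conditions: CsF (4 equiv), 8 (1.5 equiv), THF, 125 °C, sealed tube
Reagents that add atoms: none
Why: CsF strips the silyl group from C8a with loss of triflate from C4a, which can give only aryne 12 with its strained bond between C4a and C8a; the cesium carboxylate of 11 then adds through oxygen to C8a, the carbanion left at C4a attacks the carbonyl of the aryl ester just formed by way of a strained four-membered adduct, and collapse of that adduct delivers the ortho-acyl phenoxide 13. The phenoxide oxygen then adds to the β-carbon of the ynone (C2) in a 6-endo-dig oxa-Michael closure that forms ring C, and protonation at C3 should give 14. The closest known reaction type is the formal insertion of arynes into the C–O bond of carboxylic acids to give ortho-hydroxyaryl ketones, which with arylpropiolic acids continues to flavones. No stereocentre is formed. The step needs oxygen at C8a and carbon at C4a: the reactive aryne orbitals lie in the ring plane and feel substituents through the σ framework, and the 5-sulfonate is a stronger σ-acceptor than the 8-methoxy group, so the developing negative charge should settle at C4a. A tosylate is chosen at C5 because it is a far poorer leaving group than a triflate, so the C4a anion should take the acyl group faster than it expels the sulfonate, while excess CsF keeps the acid as its carboxylate and so suppresses simple O–H insertion.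

Step 7
Reactants: 14 7,8-dimethoxy-4-oxo-2-(3,4,5-trimethoxyphenyl)-4H-chromen-5-yl 4-methylbenzenesulfonate
Product: 16 3-hydroxy-7,8-dimethoxy-4-oxo-2-(3,4,5-trimethoxyphenyl)-4H-chromen-5-yl 4-methylbenzenesulfonate, via flavone epoxide 15 (not isolated)
Conditions: DMDO (acetone solution, about 4 equiv in portions), CH2Cl2, 0 °C to rt, dark; evaporation; then p-TsOH·H2O (cat.), CH2Cl2, rt
Reagents that add atoms: dimethyldioxirane, CC1(C)OO1
Why: Dioxirane epoxidation of the flavone C2=C3 bond, followed by acid-catalysed opening at C2 and loss of H3 (epoxide-to-enol isomerisation), should give the flavonol under neutral to mildly acidic conditions that the sulfonate tolerates; the two epoxide stereocentres form cis by necessity, as a racemate, and are erased in the isomerisation.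

Step 8
Reactants: 16 3-hydroxy-7,8-dimethoxy-4-oxo-2-(3,4,5-trimethoxyphenyl)-4H-chromen-5-yl 4-methylbenzenesulfonate
Product: 17 3,5-dihydroxy-7,8,3',4',5'-pentamethoxyflavone
Conditions: KOH (5 equiv), MeOH/H2O 4:1, 60 °C, argon (degassed); then 1 M HCl
Reagents that add atoms: none
Why: Alkaline S–O cleavage of an aryl sulfonate by hydroxide should be eased by the peri carbonyl, which makes the 5-phenoxide a good leaving group, and air is excluded because flavonolate anions are oxidised by O2.

Compound list
1 | 2-hydroxy-4,5-dimethoxybenzaldehyde | COc1cc(O)c(C=O)cc1OC | starting material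
2 | 2-formyl-4,5-dimethoxyphenyl 4-methylbenzenesulfonate | COc1cc(OS(=O)(=O)c2ccc(C)cc2)c(C=O)cc1OC | intermediate
3 | 2-(formyloxy)-4,5-dimethoxyphenyl 4-methylbenzenesulfonate | COc1cc(OS(=O)(=O)c2ccc(C)cc2)c(OC=O)cc1OC | intermediate
4 | 2-hydroxy-4,5-dimethoxyphenyl 4-methylbenzenesulfonate | COc1cc(OS(=O)(=O)c2ccc(C)cc2)c(O)cc1OC | intermediate
5 | 3-bromo-2-hydroxy-4,5-dimethoxyphenyl 4-methylbenzenesulfonate | COc1cc(OS(=O)(=O)c2ccc(C)cc2)c(O)c(Br)c1OC | intermediate
6 | 3-bromo-4,5-dimethoxy-2-(trimethylsilyloxy)phenyl 4-methylbenzenesulfonate | COc1cc(OS(=O)(=O)c2ccc(C)cc2)c(O[Si](C)(C)C)c(Br)c1OC | intermediate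
7 | lithium 3,4-dimethoxy-6-(tosyloxy)-2-(trimethylsilyl)phenolate | COc1cc(OS(=O)(=O)c2ccc(C)cc2)c([O-])c([Si](C)(C)C)c1OC.[Li+] | intermediate
8 | 3,4-dimethoxy-6-(tosyloxy)-2-(trimethylsilyl)phenyl trifluoromethanesulfonate | COc1cc(OS(=O)(=O)c2ccc(C)cc2)c(OS(=O)(=O)C(F)(F)F)c([Si](C)(C)C)c1OC | intermediate
9 | 5-iodo-1,2,3-trimethoxybenzene | COc1cc(I)cc(OC)c1OC | starting material
10 | propiolic acid | C#CC(=O)O | starting material
11 | 3-(3,4,5-trimethoxyphenyl)propiolic acid | COc1cc(C#CC(=O)O)cc(OC)c1OC | intermediate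
12 | 3,4-dimethoxy-6-(tosyloxy)-1,2-didehydrobenzene (aryne across the future C8a and C4a) | COC1=C(OC)C#CC(OS(=O)(=O)c2ccc(C)cc2)=C1 | intermediate
13 | cesium 2,3-dimethoxy-5-(tosyloxy)-6-[3-(3,4,5-trimethoxyphenyl)propioloyl]phenolate | COc1cc(C#CC(=O)c2c(OS(=O)(=O)c3ccc(C)cc3)cc(OC)c(OC)c2[O-])cc(OC)c1OC.[Cs+] | intermediate
14 | 7,8-dimethoxy-4-oxo-2-(3,4,5-trimethoxyphenyl)-4H-chromen-5-yl 4-methylbenzenesulfonate (5-tosyloxy-7,8,3',4',5'-pentamethoxyflavone) | COc1cc(-c2cc(=O)c3c(OS(=O)(=O)c4ccc(C)cc4)cc(OC)c(OC)c3o2)cc(OC)c1OC | intermediate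
15 | racemic cis-2,3-epoxy-7,8-dimethoxy-5-(tosyloxy)-2-(3,4,5-trimethoxyphenyl)chroman-4-one (one enantiomer drawn) | COc1cc([C@@]23O[C@@H]2C(=O)c2c(OS(=O)(=O)c4ccc(C)cc4)cc(OC)c(OC)c2O3)cc(OC)c1OC | intermediate
16 | 3-hydroxy-7,8-dimethoxy-4-oxo-2-(3,4,5-trimethoxyphenyl)-4H-chromen-5-yl 4-methylbenzenesulfonate | COc1cc(-c2oc3c(OC)c(OC)cc(OS(=O)(=O)c4ccc(C)cc4)c3c(=O)c2O)cc(OC)c1OC | intermediate
17 | 3,5-dihydroxy-7,8,3',4',5'-pentamethoxyflavone | COc1cc(-c2oc3c(OC)c(OC)cc(O)c3c(=O)c2O)cc(OC)c1OC | target

Total step count: 8. Longest linear sequence: 7 steps (steps 1, 2, 3, 4, 6, 7, 8); step 5 supplies the second fragment.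

Steps most likely to fail

1. Step 6. The carboxylate may add in the reverse sense, with oxygen at C4a, if the 8-methoxy group competes with the 5-sulfonate as director. The C4a anion may also expel the neighbouring sulfonate before acyl transfer, or be protonated, which stops the sequence at the aryl ester. The propiolate may lose CO2 at 125 °C. Fallback: ring C is built by the chalcone route, in which O1 is an existing phenol oxygen and the orientation cannot be mistaken. It sets out from iodide 9. Iodine–magnesium exchange (i-PrMgCl·LiCl, THF, −20 °C) and formylation with DMF should give 3,4,5-trimethoxybenzaldehyde F1. Claisen–Schmidt condensation of this aldehyde with purchased 2'-hydroxy-3',4',6'-trimethoxyacetophenone (KOH, EtOH, rt) should give (E)-1-(2-hydroxy-3,4,6-trimethoxyphenyl)-3-(3,4,5-trimethoxyphenyl)prop-2-en-1-one F2. Oxidative cyclisation of the chalcone (I2 cat., DMSO, 130 °C) should give 5,7,8,3',4',5'-hexamethoxyflavone F3. Chelation-controlled cleavage of its peri methyl ether (BCl3, CH2Cl2, 0 °C) should give 5-hydroxy-7,8,3',4',5'-pentamethoxyflavone F4. Tosylation of this phenol (TsCl, K2CO3, acetone, reflux) comes back to the route at 14.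

2. Step 4. n-BuLi may attack the sulfonyl sulfur instead of exchanging bromine, or the tosyl group may migrate to the neighbouring phenoxide before triflation, which would scramble the two sulfonates. Fallback: the lithiation is carried out before any sulfonate is present. It sets out from aldehyde 1. Bromination ortho to the hydroxyl (NBS, MeCN, 0 °C) should give 3-bromo-2-hydroxy-4,5-dimethoxybenzaldehyde F5. Dakin oxidation (H2O2, NaOH, then acid) should give 3-bromo-4,5-dimethoxybenzene-1,2-diol F6. Silylation of both hydroxyls with HMDS should give 3-bromo-4,5-dimethoxy-1,2-bis(trimethylsilyloxy)benzene F7. Treatment with n-BuLi at −78 °C, retro-Brook migration and mild aqueous NH4Cl work-up should give 4,5-dimethoxy-3-(trimethylsilyl)benzene-1,2-diol F8. Tosylation of the hydroxyl remote from the bulky silyl group (TsCl 1 equiv, Et3N, CH2Cl2, −20 °C) should give 2-hydroxy-4,5-dimethoxy-3-(trimethylsilyl)phenyl 4-methylbenzenesulfonate F9. Triflation of the remaining hydroxyl (Tf2O, pyridine, CH2Cl2, 0 °C) comes back to the route at 8.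

3. Step 7. Epoxidation of the electron-poor C2=C3 bond may be slow, so that oxidation of the electron-rich ring B competes. Fallback: electrophilic oxidation is replaced by deprotonation. It sets out from 14. Lithiation at C3, directed by the C4 carbonyl (LDA, THF, −78 °C), and trapping with B(OMe)3 should give dimethyl [7,8-dimethoxy-4-oxo-5-(tosyloxy)-2-(3,4,5-trimethoxyphenyl)-4H-chromen-3-yl]boronate F10. Oxidation of its C–B bond (H2O2, AcOH, 0 °C to rt) comes back to the route at 16.

Further compounds
F1 | step 6 | 3,4,5-trimethoxybenzaldehyde | COc1cc(C=O)cc(OC)c1OC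
F2 | step 6 | (E)-1-(2-hydroxy-3,4,6-trimethoxyphenyl)-3-(3,4,5-trimethoxyphenyl)prop-2-en-1-one | COc1cc(/C=C/C(=O)c2c(O)c(OC)c(OC)cc2OC)cc(OC)c1OC
F3 | step 6 | 5,7,8,3',4',5'-hexamethoxyflavone | COc1cc(-c2cc(=O)c3c(OC)cc(OC)c(OC)c3o2)cc(OC)c1OC
F4 | step 6 | 5-hydroxy-7,8,3',4',5'-pentamethoxyflavone | COc1cc(-c2cc(=O)c3c(O)cc(OC)c(OC)c3o2)cc(OC)c1OC
F5 | step 4 | 3-bromo-2-hydroxy-4,5-dimethoxybenzaldehyde | COc1cc(C=O)c(O)c(Br)c1OC
F6 | step 4 | 3-bromo-4,5-dimethoxybenzene-1,2-diol | COc1cc(O)c(O)c(Br)c1OC
F7 | step 4 | 3-bromo-4,5-dimethoxy-1,2-bis(trimethylsilyloxy)benzene | COc1cc(O[Si](C)(C)C)c(O[Si](C)(C)C)c(Br)c1OC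
F8 | step 4 | 4,5-dimethoxy-3-(trimethylsilyl)benzene-1,2-diol | COc1cc(O)c(O)c([Si](C)(C)C)c1OC
F9 | step 4 | 2-hydroxy-4,5-dimethoxy-3-(trimethylsilyl)phenyl 4-methylbenzenesulfonate | COc1cc(OS(=O)(=O)c2ccc(C)cc2)c(O)c([Si](C)(C)C)c1OC
F10 | step 7 | dimethyl [7,8-dimethoxy-4-oxo-5-(tosyloxy)-2-(3,4,5-trimethoxyphenyl)-4H-chromen-3-yl]boronate | COc1cc(-c2oc3c(OC)c(OC)cc(OS(=O)(=O)c4ccc(C)cc4)c3c(=O)c2B(OC)OC)cc(OC)c1OC
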